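The numbers of this flask stand for no real mixture; what happens was integrated by code.

In a one-step world the recipe would not matter: whatever is charged becomes product. Here the flasks share a charge and differ in how, when and at what temperature it enters.

common to all: starting material 35 mM; third substrate 35.0 mM; time 20 min

| run | coupling partner | second substrate | temperature | remark |
|---|---|---|---|---|
| alder | 35.0 mM (fed, over 15 min) | 175 mM | 5 °C | all else is in the flask from the start; the feed brings no volume worth counting |
| birch | 35.0 mM | 175 mM |  | everything together at the start at −25 °C, warmed to 5 °C at 15 min |
| ash | 35.0 mM (fed, over 15 min) | 175 mM |  | the addition at −25 °C, then warmed to 5 °C; the feed brings no volume worth counting |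
| elm | 35.0 mM | 175 mM | 5 °C | everything together at the start |
| oak | 35.0 mM | 175 mM (in portions, 3, over 15 min) | 5 °C | first portion at the start, last at 15 min |

    starting material + coupling partner → target (k1 = 9.74 M⁻¹ min⁻¹, Ea1 = 42.0 kJ mol⁻¹)
    second substrate + coupling partner → second product (k2 = 1.40 M⁻¹ min⁻¹, Ea2 = 54.0 kJ mol⁻¹)
    third substrate + coupling partner → third product (k3 = 1.40 M⁻¹ min⁻¹, Ea3 = 40.0 kJ mol⁻¹)
    2 starting material → self-condensation product (k4 = 0.284 M⁻¹ min⁻¹, Ea4 = 59.0 kJ mol⁻¹)
    starting material + target ⇌ idle adduct, settled at all times (K5 = 1200 M⁻¹, ΔH5 = −68.0 kJ mol⁻¹)
    (constants at 5 °C)

- which flask leads in amount of self-condensation product, in percent of the starting material charged ("all alike" within 1.5 percentage points) (alder / birch / ash / elm / oak / all alike)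
- how much self-condensation product is there at the end, in percent of the starting material charged: alder
- how much self-condensation product is there at the end, in percent of the starting material charged: birch
- how much self-condensation product is there at the end, in percent of the starting material charged: ash
- how much self-condensation product is there at the end, in percent of the starting material charged: elm
- how much self-condensation product is there at the end, in percent of the starting material charged: oak

- in percentages every species weighs as the starting material in it: one self-condensation product or idle adduct counts as two
- for target the idle adduct is counted in
- for a step with 2 of a species take k times the square, and two of it per event
- all constants are for 5 °C and move with temperature by the activation energies and enthalpies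
- in an amount of target, one idle adduct counts as one target

I divided one rate by another. Self-condensation at full charge uses starting material at twice its constant times the charge squared, while in alder the coupling partner arrives at its charge over the feed time. For alder the quotient is 0.298; I called it the loss number, a Damköhler number: the fraction of the charge that self-condensation takes, at undiminished strength, per charge of partner delivered.

The free fraction does not stay whole. The adduct constant times the charge is 42, so target, as it forms, goes on to tie up further starting material as idle adduct. If the free fraction fell straight from one to nothing over the feed, the mean of its square would be a third, so I expected about 9.94% in alder.

Where the partner stands in the flask from the start, the rate of the first step takes the place of the feed rate in the quotient, and feed time drops out. The number is then 0.0583 for elm and, in the cold, 0.0240 for birch. I therefore put alder above elm and birch.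

One number was not enough, though. Birch's warm last 5.00 min is worth 0.0994 times the square of the free fraction then, and that tail is larger than birch's number before the square is applied. The loss number does not give that fraction, so I committed to no figure for the cold flasks.

The forecast named alder, with 10.5% there (range 8.5% to 12.5%), 1.6% in birch, 2.3% in ash, 3.9% in elm and 2.2% in oak, holding that “slow feeding at 5 °C leaves free starting material high for a long time”. Its alder figure stands above mine.

The simulation gave alder as leader, with 12.5%, against 1.50% in birch, 2.37% in ash, 4.05% in elm and 2.52% in oak. Alder ended with 20.3% of its starting material free, not nothing, and its answer over the loss number reads 0.420, above the 0.333 I had reckoned with. In birch the number goes with starting material over partner, so 14 mM of starting material cuts it to 0.00959, and taking birch's answer down in step gives 0.602%; the neighbour flask, birch with that charge, gave 0.525%.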